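**Retrosynthetic overview**
- The central CH2 is cut back to formaldehyde and two identical acylphloroglucinol halves. In the forward sense one half is hydroxymethylated, dehydrates to an ortho-quinone methide, and a second half adds to it in an intermolecular Michael reaction.
- The monomeric ketone is traced to its ring carboxylate. A CO2Me group blocks the position between the two hydroxyls until the end and is removed by saponification and decarboxylation.
- The isovaleryl group goes in by Friedel–Crafts acylation at the last free ring position. The C-methyl comes from formylation and hydrogenolysis of a mirror-symmetric 2,6-dihydroxy-4-methoxybenzoate, so neither step has a regiochemical choice.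
- That benzoate comes from selective 4-O-methylation of methyl 2,4,6-trihydroxybenzoate.
- No ring is formed. Both benzene rings come from the starting benzoate, and the substituents are installed in the order OMe, C-Me, acyl, loss of CO2, CH2 bridge.

Assumption: the target SMILES has no stereocentre or stereogenic double bond, so the compound is achiral and no enantiocontrol is needed.

**Step 1**
Reactants: 1 methyl 2,4,6-trihydroxybenzoate; 2 dimethyl sulfate
Product: 3 methyl 2,6-dihydroxy-4-methoxybenzoate
Conditions: Me2SO4 (1.0 equiv), K2CO3 (1.0 equiv), acetone, rt to 40 °C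
Reagents that add atoms: dimethyl sulfate (COS(=O)(=O)OC)
Why: Williamson O-methylation in which one equivalent of base deprotonates only the most acidic, non-chelated 4-OH (para to the ester), while the 2- and 6-OH are held by hydrogen bonding to the ester.

**Step 2**
Reactants: 3 methyl 2,6-dihydroxy-4-methoxybenzoate; 4 N,N-dimethylformamide
Product: 6 methyl 3-formyl-2,6-dihydroxy-4-methoxybenzoate, via aryl iminium chloride 5 (not isolated)
Conditions: POCl3 (1.2 equiv), DMF, MeCN, 0 °C to rt; then H2O, 50 °C
Reagents that add atoms: N,N-dimethylformamide (CN(C)C=O); water (O)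
Why: Vilsmeier–Haack formylation of a ring activated by three oxygen donors, whose two free positions are equivalent by symmetry, so one mono-aldehyde forms and the formyl group deactivates the ring against a second attack.

**Step 3**
Reactants: 6 methyl 3-formyl-2,6-dihydroxy-4-methoxybenzoate
Product: 8 methyl 2,6-dihydroxy-4-methoxy-3-methylbenzoate, via benzylic alcohol 7 (not isolated)
Conditions: H2 (1–3 atm), 10% Pd/C, AcOH, cat. HCl, rt
Reagents that add atoms: none
Why: Catalytic hydrogenolysis of an electron-rich ortho-hydroxybenzaldehyde, in which the benzylic alcohol 7 ionises readily under acid and is cleaved to the methyl group while ester, ether and ring are untouched.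

**Step 4**
Reactants: 8 methyl 2,6-dihydroxy-4-methoxy-3-methylbenzoate; 9 3-methylbutanoic anhydride
Product: 11 methyl 2,6-dihydroxy-4-methoxy-3-methyl-5-(3-methylbutanoyl)benzoate, via difluoroboron chelate 10 (not isolated)
Conditions: (iBuCO)2O (1.5 equiv), BF3·OEt2 (neat, about 4 equiv), 70 °C; then MeOH/H2O, reflux
Reagents that add atoms: 3-methylbutanoic anhydride (CC(C)CC(=O)OC(=O)CC(C)C)
Why: Friedel–Crafts C-acylation at the only remaining ring position (the ester blocks the site between the hydroxyls), with BF3 chosen because it holds the new ketone as a BF2 chelate to the neighbouring OH and does not cleave the adjacent aryl methyl ether.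

**Step 5**
Reactants: 11 methyl 2,6-dihydroxy-4-methoxy-3-methyl-5-(3-methylbutanoyl)benzoate
Product: 13 1-(4,6-dihydroxy-2-methoxy-3-methylphenyl)-3-methylbutan-1-one, via carboxylic acid 12 (not isolated)
Conditions: 2 M aq. NaOH, N2, 90 °C; then 3 M HCl to pH 1, 50 °C
Reagents that add atoms: none
Why: Saponification followed by protodecarboxylation, since the free 2,6-dihydroxy-4-alkoxybenzoic acid behaves as a vinylogous β-keto acid and loses CO2 on gentle warming in acid, unmasking the ring CH between the two hydroxyls.

**Step 6**
Reactants: 13 1-(4,6-dihydroxy-2-methoxy-3-methylphenyl)-3-methylbutan-1-one (2 equiv); 14 formaldehyde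
Product: 17 1,1'-[methylenebis(2,4-dihydroxy-6-methoxy-5-methyl-3,1-phenylene)]bis(3-methylbutan-1-one), via hydroxymethyl phenol 15 (not isolated), via ortho-quinone methide 16 (not isolated)
Conditions: 37% aq. HCHO (0.5 equiv per 13), 1% aq. KOH, N2, 0 °C to rt; then 1 M HCl
Reagents that add atoms: formaldehyde (C=O)
Why: Base-mediated hydroxymethylation (Lederer–Manasse, an aldol-type addition of the phenolate to formaldehyde), dehydration to quinone methide 16 and intermolecular Michael addition of a second phenolate of 13, with no oligomers possible because each ring has a single free position.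

**Compound list**
1 | methyl 2,4,6-trihydroxybenzoate | COC(=O)c1c(O)cc(O)cc1O | starting material
2 | dimethyl sulfate | COS(=O)(=O)OC | starting material
3 | methyl 2,6-dihydroxy-4-methoxybenzoate | COC(=O)c1c(O)cc(OC)cc1O | intermediate
4 | N,N-dimethylformamide | CN(C)C=O | starting material
5 | [2,6-dihydroxy-4-methoxy-3-(methoxycarbonyl)phenyl]methylidene-dimethyliminium chloride (aryl iminium chloride) | COC(=O)c1c(O)cc(OC)c(C=[N+](C)C)c1O.[Cl-] | intermediate
6 | methyl 3-formyl-2,6-dihydroxy-4-methoxybenzoate | COC(=O)c1c(O)cc(OC)c(C=O)c1O | intermediate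
7 | methyl 2,6-dihydroxy-3-(hydroxymethyl)-4-methoxybenzoate (benzylic alcohol) | COC(=O)c1c(O)cc(OC)c(CO)c1O | intermediate
8 | methyl 2,6-dihydroxy-4-methoxy-3-methylbenzoate | COC(=O)c1c(O)cc(OC)c(C)c1O | intermediate
9 | 3-methylbutanoic anhydride (isovaleric anhydride) | CC(C)CC(=O)OC(=O)CC(C)C | starting material
10 | difluoroboron chelate of 11 (BF2 bridging the ketone oxygen and the adjacent phenol oxygen in a six-membered ring) | COC(=O)c1c(O)c(C)c(OC)c2c1O[B-](F)(F)[O+]=C2CC(C)C | intermediate
11 | methyl 2,6-dihydroxy-4-methoxy-3-methyl-5-(3-methylbutanoyl)benzoate | COC(=O)c1c(O)c(C)c(OC)c(C(=O)CC(C)C)c1O | intermediate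
12 | 2,6-dihydroxy-4-methoxy-3-methyl-5-(3-methylbutanoyl)benzoic acid | OC(=O)c1c(O)c(C)c(OC)c(C(=O)CC(C)C)c1O | intermediate
13 | 1-(4,6-dihydroxy-2-methoxy-3-methylphenyl)-3-methylbutan-1-one | COc1c(C)c(O)cc(O)c1C(=O)CC(C)C | intermediate
14 | formaldehyde | C=O | starting material
15 | 1-[4,6-dihydroxy-5-(hydroxymethyl)-2-methoxy-3-methylphenyl]-3-methylbutan-1-one | COc1c(C)c(O)c(CO)c(O)c1C(=O)CC(C)C | intermediate
16 | 5-hydroxy-3-methoxy-2-methyl-6-methylidene-4-(3-methylbutanoyl)cyclohexa-2,4-dien-1-one (ortho-quinone methide) | C=C1C(=O)C(C)=C(OC)C(C(=O)CC(C)C)=C1O | intermediate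
17 | 3',3'''-methylenebis(2',4'-dihydroxy-6'-methoxy-β,5'-dimethylbutyrophenone), achiral | COc1c(C)c(O)c(Cc2c(O)c(C)c(OC)c(C(=O)CC(C)C)c2O)c(O)c1C(=O)CC(C)C | target

**Totals**
Total step count: 6.
Longest linear sequence: 6 steps (1 to 17); both halves of the target come from the same monomer 13.

**Steps most likely to fail, with fallbacks**

Step 4 is the most uncertain. The ring of 8 is ester-deactivated and the free position is flanked on both sides, so acylation may be sluggish, and a Lewis acid could demethylate the ether next to the new ketone. The fallback sets out from 8 and comes back at 11, building the ketone from an aldehyde instead of by acylation. Vilsmeier–Haack formylation of 8 (POCl3, DMF, MeCN, the reaction already used on 3) gives the aryl iminium chloride F1. Aqueous hydrolysis then gives methyl 3-formyl-2,6-dihydroxy-4-methoxy-5-methylbenzoate F2. Excess isobutylmagnesium bromide with CeCl3 in THF at −40 °C adds to the aldehyde; two equivalents are consumed by the phenols, whose magnesium salts also shield the ester. This gives racemic methyl 2,6-dihydroxy-3-(1-hydroxy-3-methylbutyl)-4-methoxy-5-methylbenzoate F3. Benzylic oxidation with DDQ in dioxane at rt then gives ketone 11 and removes the temporary stereocentre.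

Step 5 is next. The ester sits between two phenoxides and may resist hydroxide, and prolonged hot alkali could start to cleave the aryl ketone. The fallback sets out from 11 and comes back at 12, replacing acyl–oxygen cleavage by alkyl–oxygen cleavage. Lithium iodide in ethyl acetate at reflux attacks the ester O-methyl group by SN2, which is insensitive to shielding of the carbonyl and too mild to touch the aryl methyl ether. This gives lithium 2,6-dihydroxy-4-methoxy-3-methyl-5-(3-methylbutanoyl)benzoate F4. Acidification with 1 M HCl gives acid 12, which decarboxylates to 13 on warming as in the route.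

Step 6 is third. The coupling may stop at the hydroxymethyl stage, or the electron-rich phenolates may oxidise in aqueous base. The fallback sets out from 13 and comes back at 16, and from there at 17, separating activation from coupling. Mannich reaction of 13 with N,N-dimethylmethyleneiminium iodide (Eschenmoser's salt) in MeCN/CH2Cl2 at rt gives the isolable Mannich base 1-[5-(dimethylaminomethyl)-4,6-dihydroxy-2-methoxy-3-methylphenyl]-3-methylbutan-1-one F5. Heating F5 with one equivalent of 13 in dioxane at 100 °C expels dimethylamine to give quinone methide 16 under neutral, formaldehyde-free conditions, and Michael addition of 13 gives 17.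

**Further compounds**
F1 | step 4 | [2,6-dihydroxy-4-methoxy-3-(methoxycarbonyl)-5-methylphenyl]methylidene-dimethyliminium chloride (aryl iminium chloride) | COC(=O)c1c(O)c(C)c(OC)c(C=[N+](C)C)c1O.[Cl-]
F2 | step 4 | methyl 3-formyl-2,6-dihydroxy-4-methoxy-5-methylbenzoate | COC(=O)c1c(O)c(C)c(OC)c(C=O)c1O
F3 | step 4 | methyl 2,6-dihydroxy-3-(1-hydroxy-3-methylbutyl)-4-methoxy-5-methylbenzoate (racemic) | COC(=O)c1c(O)c(C)c(OC)c(C(O)CC(C)C)c1O
F4 | step 5 | lithium 2,6-dihydroxy-4-methoxy-3-methyl-5-(3-methylbutanoyl)benzoate | [Li+].[O-]C(=O)c1c(O)c(C)c(OC)c(C(=O)CC(C)C)c1O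
F5 | step 6 | 1-[5-(dimethylaminomethyl)-4,6-dihydroxy-2-methoxy-3-methylphenyl]-3-methylbutan-1-one | COc1c(C)c(O)c(CN(C)C)c(O)c1C(=O)CC(C)C
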